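I decided to follow one molecule of coupling partner through the flask, not the catalyst. Starting material and coupling partner join to target under a free catalyst, and Thursday's run is asked for at 600 min.

| flask | starting material | coupling partner | free catalyst | time |
|---|---|---|---|---|
| Sunday's | 0.500 M | 0.500 M | 0.0400 M |  |
| Tuesday's | 0.300 M | 0.300 M | 0.0400 M |  |
| Wednesday's | 0.500 M | 1.00 M | 0.0400 M |  |
| Monday's | 0.500 M | 0.500 M | 0.0600 M |  |
| Thursday's | 0.500 M | 0.500 M | 0.0400 M | 600 min |

| run | time / min | [target] / M |
|---|---|---|
| Sunday's run | 19 | 0.0647 |
| Sunday's run | 38 | 0.0866 |
| Sunday's run | 56 | 0.1010 |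
| Sunday's run | 75 | 0.1023 |
| Sunday's run | 94 | 0.1074 |
| Sunday's run | 110 | 0.1075 |
| Sunday's run | 130 | 0.1088 |
| Sunday's run | 150 | 0.1108 |
| Tuesday's run | 19 | 0.0429 |
| Tuesday's run | 38 | 0.0581 |
| Tuesday's run | 56 | 0.0667 |
| Tuesday's run | 75 | 0.0679 |
| Tuesday's run | 94 | 0.0690 |
| Tuesday's run | 110 | 0.0717 |
| Tuesday's run | 130 | 0.0681 |
| Tuesday's run | 150 | 0.0717 |
| Wednesday's run | 19 | 0.0965 |
| Wednesday's run | 38 | 0.1175 |
| Wednesday's run | 56 | 0.1282 |
| Wednesday's run | 75 | 0.1307 |
| Wednesday's run | 94 | 0.1347 |
| Wednesday's run | 110 | 0.1332 |
| Wednesday's run | 130 | 0.1405 |
| Wednesday's run | 150 | 0.1405 |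
| Monday's run | 19 | 0.1001 |
| Monday's run | 38 | 0.1243 |
| Monday's run | 56 | 0.1351 |
| Monday's run | 75 | 0.1353 |
| Monday's run | 94 | 0.1468 |
| Monday's run | 110 | 0.1493 |
| Monday's run | 130 | 0.1464 |
| Monday's run | 150 | 0.1514 |

(standard deviation of a reading: 0.002 M)

- Overall: starting material + coupling partner -> target, with free catalyst as catalyst.
- Constant volume, constant temperature.
- What is held in complexes is read along with the free species.
- An order is taken over about fifteen percent of the charge, up and down.

- the power of [coupling partner] that the first rate follows, about the charge of the Sunday's run; measure it at two percent of starting material made into target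
- the power of [free catalyst] that the first rate follows, about the charge of the Sunday's run; measure it at two percent of starting material made into target
- target in the Thursday's run at 600 min, as a share of the starting material charged

I turned the question round. For Thursday's run to end with its starting material turned, every molecule of coupling partner has to end in target, since the two charges are equal. So my measure was the share of the charged coupling partner that stands as target at the last reading, its yield on coupling partner: 22.2% in Sunday's run, a long way from a finish.

That share moved. In Wednesday's run, with twice the coupling partner, it was lower than Sunday's, at 14.1%. In Monday's run, with more catalyst, it was higher, at 30.3%. Wednesday's target over Sunday's also shrank, from 1.49 at 19 min to 1.27 at 150 min.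

I read a fork in these numbers. A molecule of coupling partner goes on to target through the catalyst, or it leaves by a second way that gains as coupling partner rises. Thursday's run has Sunday's charge, so I carried Sunday's share over, which made 22.2% of its starting material.

The forecast gave 0.65 for the order in coupling partner, 1.2 for the order in catalyst and 22.6% for Thursday's run, on the ground that “The plateau scales with catalyst, so this is catalyst death, not equilibrium”. Its figure for Thursday lies close to mine, but the grounds differ.

The flask gave 0.93, 1.1 and 22.8%. The order in coupling partner stood above the forecast's, and the other two fell within their margins.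

    free catalyst + starting material ⇌ catalyst-substrate complex (7.140 M⁻¹ min⁻¹, 0.4164 min⁻¹)
    catalyst-substrate complex + coupling partner → target + free catalyst (0.5262 M⁻¹ min⁻¹)
    free catalyst → spent catalyst (0.07620 min⁻¹)
    2 coupling partner → lost reagent (0.1374 M⁻¹ min⁻¹)

Thursday's share of its coupling partner came to 22.8% at 600 min, beside Sunday's 22.2% at 150 min. The second way at the fork is the step that turns two coupling partner into lost reagent, and it is the main reason for Thursday's low share. In Thursday's flask run without that step, the share stood at 62.5% instead of 22.8%.

(The data were generated by integration with constants of no real substance; scatter was added.)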